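**Plan**

1. Lignan locants: the oxolane ring is O–C7(aryl)–C8(C9H2O‑ester)–C8'(C7'H(OH)aryl)–C9'H2. The retrosynthesis cuts, in order: the C9O–acyl ester bond, the C7'–H bond (ketone reduction), the C7'–aryl bond, then the lactone C7'–O bond together with the ring bond C8–C8' (ring‑contraction retron), the C8–C9 bond (formaldehyde aldol), and last C7–C8 and O–C9' of a six‑membered pyranone (hetero‑Diels–Alder).
2. Enabling feature: C8' carries a carbonyl‑level carbon (C7') and its neighbour C8 carries a cis CH2OH. If C7' is put into the ring between C8 and C8', the oxolane becomes an oxan‑4‑one; its α‑diazo derivative contracts and ejects C7' as a ketene that the C9 hydroxyl captures as a cis‑fused γ‑lactone.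
3. Forward order: pyranone ring (hetero‑Diels–Alder), C9 branch, diazo group, ring contraction to the oxolane with lactone closure, then the second aryl group, the coumarate, the carbinol, and desilylation.
4. Stereochemistry: C7 from a chiral titanium BINOLate; C8 trans to C7 by 1,2‑induction (also the stable epimer); C8' from the cis ring fusion enforced in the key step; C7' by CBS reduction, expected to be reinforced by the Felkin–Anh bias.
5. Phenols travel as TBS ethers; the C9 hydroxyl is held as a triethylsilyl ether only until the diazo group is in place.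

Key step: step 6

**Route**

Step 1
Reactants: 1 vanillin
Product: 2 4-(tert-butyldimethylsilyloxy)-3-methoxybenzaldehyde
Conditions: TBSCl, imidazole, CH2Cl2, rt
Reagents that add atoms: tert-butyldimethylsilyl chloride CC(C)(C)[Si](C)(C)Cl
Why: Imidazole-mediated O-silylation of the phenol, which masks the acidic OH for the later enolate, hydride and aryllithium steps and is cleaved by fluoride at the end.

Step 2
Reactants: 2 4-(tert-butyldimethylsilyloxy)-3-methoxybenzaldehyde; 3 (E)-1-methoxy-3-(trimethylsilyloxy)buta-1,3-diene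
Product: 5 (S)-2-[4-(tert-butyldimethylsilyloxy)-3-methoxyphenyl]-2,3-dihydro-4H-pyran-4-one, via Mukaiyama aldol adduct 4 (not isolated)
Conditions: (S)-BINOL (20 mol%), Ti(OiPr)4 (10 mol%), 4 Å molecular sieves, Et2O, −20 °C; then CF3CO2H, CH2Cl2, 0 °C
Reagents that add atoms: none
Why: Chiral Lewis acid-catalysed hetero-Diels–Alder reaction in its Mukaiyama aldol/cyclisation form, in which the titanium BINOLate shields one aldehyde face so that the diene CH2 terminus should create C7 as S ((S)-BINOL is chosen by analogy with benzaldehyde) and acid closes the dihydropyranone with loss of methanol.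

Step 3
Reactants: 5 (S)-2-[4-(tert-butyldimethylsilyloxy)-3-methoxyphenyl]-2,3-dihydro-4H-pyran-4-one
Product: 8 (2S,3R)-2-[4-(tert-butyldimethylsilyloxy)-3-methoxyphenyl]-3-[(triethylsilyloxy)methyl]-2,3-dihydro-4H-pyran-4-one, via lithium dienolate 6 (not isolated), via lithium alkoxide 7 (not isolated)
Conditions: LiN(iPr)2, THF, −78 °C; CH2O (monomer in THF), −78 °C; then Et3SiCl, −78 → −20 °C
Reagents that add atoms: formaldehyde C=O; chlorotriethylsilane CC[Si](Cl)(CC)CC
Why: Kinetic deprotonation at C3 (the only enolisable position), aldol addition to formaldehyde and in situ O-silylation, in which the electrophile should enter C3 (lignan C8) anti to the neighbouring C2 aryl group to give the 2,3-trans product, also the more stable epimer.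

Step 4
Reactants: 8 (2S,3R)-2-[4-(tert-butyldimethylsilyloxy)-3-methoxyphenyl]-3-[(triethylsilyloxy)methyl]-2,3-dihydro-4H-pyran-4-one
Product: 11 (2S,3R)-2-[4-(tert-butyldimethylsilyloxy)-3-methoxyphenyl]-5-diazo-3-[(triethylsilyloxy)methyl]tetrahydro-4H-pyran-4-one, via lithium enolate 9 (not isolated), via trifluoroacetyl ketone 10 (not isolated)
Conditions: Li[HB(sBu)3] (L-Selectride), THF, −78 °C; CF3CO2CH2CF3, −78 °C; aq. HCl work-up; then MsN3, Et3N, H2O (1 equiv), MeCN, rt
Reagents that add atoms: methanesulfonyl azide CS(=O)(=O)N=[N+]=[N-]; 2,2,2-trifluoroethyl trifluoroacetate O=C(OCC(F)(F)F)C(F)(F)F (its trifluoroacetyl group is carried by 10 only and leaves again)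
Why: Conjugate hydride reduction of the vinylogous ester gives the C4–C5 enolate regiospecifically, C-trifluoroacetylation activates C5, and Regitz-type deacylative diazo transfer puts the diazo group only at C5; no stereocentre is formed and C3 stays trans to C2.

Step 5
Reactants: 11 (2S,3R)-2-[4-(tert-butyldimethylsilyloxy)-3-methoxyphenyl]-5-diazo-3-[(triethylsilyloxy)methyl]tetrahydro-4H-pyran-4-one
Product: 12 (2S,3R)-2-[4-(tert-butyldimethylsilyloxy)-3-methoxyphenyl]-5-diazo-3-(hydroxymethyl)tetrahydro-4H-pyran-4-one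
Conditions: PPTS (0.2 equiv), MeOH, 0 °C
Reagents that add atoms: none
Why: Acid-catalysed methanolysis of the primary triethylsilyl ether, which should spare the acid-stable aryl TBS ethers and the acceptor-stabilised diazo ketone, frees the hydroxyl that serves as the internal ketene trap.

Step 6
Reactants: 12 (2S,3R)-2-[4-(tert-butyldimethylsilyloxy)-3-methoxyphenyl]-5-diazo-3-(hydroxymethyl)tetrahydro-4H-pyran-4-one
Product: 14 (3aR,4S,6aR)-4-[4-(tert-butyldimethylsilyloxy)-3-methoxyphenyl]tetrahydro-1H,3H-furo[3,4-c]furan-1-one, via oxolanylidene ketene 13 (not isolated)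
Conditions: hν (365 nm LED), CH2Cl2 (0.01 M), 0 °C
Reagents that add atoms: none
Why: Photoexcitation of the ring-locked s-cis α-diazo ketone expels N2 with a 1,2-shift of C3 (lignan C8) from the carbonyl carbon to the diazo carbon (Wolff rearrangement), so the six-membered oxanone contracts to the oxolane and the former ring carbonyl carbon becomes the exocyclic ketene carbon, the future C7'. The closest known reaction type is the photochemical Wolff ring contraction of cyclic 2-diazo ketones with capture of the ketene by an alcohol, here made intramolecular. The oxolane arises by the 1,2-carbon shift (six to five), and the γ-lactone closes by 5-exo-dig attack of the C9 hydroxyl on the ketene carbonyl carbon. The migrating C8 keeps its configuration and C7 is untouched; the new centre C8' is set when its C–H bond forms inside the bicyclic frame, which can only be cis-fused, so C8' is dictated by C8. The step needs the carbon shift to outrun 1,2-hydride shift from the neighbouring OCH2 group and O–H insertion; direct irradiation of the s-cis-locked diazo ketone at 0 °C favours the concerted shift, and the equatorial CH2OH cannot reach the diazo carbon without a strained bridged ring. High dilution suppresses intermolecular ketene capture and dimerisation.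

Step 7
Reactants: 15 4-bromo-2-methoxyphenol
Product: 16 (4-bromo-2-methoxyphenoxy)(tert-butyl)dimethylsilane
Conditions: TBSCl, imidazole, CH2Cl2, rt
Reagents that add atoms: tert-butyldimethylsilyl chloride CC(C)(C)[Si](C)(C)Cl
Why: Standard phenol O-silylation, giving the aryl bromide that becomes the C7' aryl nucleophile.

Step 8
Reactants: 16 (4-bromo-2-methoxyphenoxy)(tert-butyl)dimethylsilane; 14 (3aR,4S,6aR)-4-[4-(tert-butyldimethylsilyloxy)-3-methoxyphenyl]tetrahydro-1H,3H-furo[3,4-c]furan-1-one
Product: 19 [4-(tert-butyldimethylsilyloxy)-3-methoxyphenyl][(3R,4R,5S)-5-[4-(tert-butyldimethylsilyloxy)-3-methoxyphenyl]-4-(hydroxymethyl)oxolan-3-yl]methanone, via aryllithium 17 (not isolated), via lithium hemiketal alkoxide 18 (not isolated)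
Conditions: 16, n-BuLi, THF, −78 °C; then 14, −78 °C; aq. NH4Cl quench at −78 °C
Reagents that add atoms: none
Why: Bromine–lithium exchange followed by single addition of the aryllithium to the γ-lactone, whose tetrahedral lithium alkoxide is stable at −78 °C and so prevents a second addition; 19 should rest in equilibrium with its cyclic hemiketal tautomer, which keeps C8 and C8' cis.

Step 9
Reactants: 20 (E)-p-coumaric acid
Product: 22 (E)-3-[4-(tert-butyldimethylsilyloxy)phenyl]prop-2-enoic acid, via bis-silyl derivative 21 (not isolated)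
Conditions: TBSCl (2.2 equiv), imidazole, DMF, rt; then AcOH, THF/H2O, rt
Reagents that add atoms: tert-butyldimethylsilyl chloride CC(C)(C)[Si](C)(C)Cl
Why: Exhaustive silylation and selective hydrolysis of the labile silyl ester leave the phenol protected and the acid free.

Step 10
Reactants: 19 the keto alcohol of step 8; 22 (E)-3-[4-(tert-butyldimethylsilyloxy)phenyl]prop-2-enoic acid
Product: 23 [(2S,3R,4R)-4-[4-(tert-butyldimethylsilyloxy)-3-methoxybenzoyl]-2-[4-(tert-butyldimethylsilyloxy)-3-methoxyphenyl]oxolan-3-yl]methyl (E)-3-[4-(tert-butyldimethylsilyloxy)phenyl]prop-2-enoate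
Conditions: DCC, DMAP (0.1 equiv), CH2Cl2, 0 °C
Reagents that add atoms: none
Why: Steglich esterification of the primary hydroxyl of the open-chain tautomer, which drains the hemiketal equilibrium; the low temperature and catalytic DMAP are meant to leave the enolisable C8' centre untouched.

Step 11
Reactants: 23 the keto ester of step 10
Product: 24 [(2S,3R,4R)-2-[4-(tert-butyldimethylsilyloxy)-3-methoxyphenyl]-4-[(S)-[4-(tert-butyldimethylsilyloxy)-3-methoxyphenyl](hydroxy)methyl]oxolan-3-yl]methyl (E)-3-[4-(tert-butyldimethylsilyloxy)phenyl]prop-2-enoate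
Conditions: 2-methyl-CBS-oxazaborolidine (0.5 equiv; the enantiomer that furnishes the (S)-carbinol), BH3·SMe2, THF, −30 °C
Reagents that add atoms: none
Why: CBS reduction of the aryl ketone, with the aryl group as the large substituent and the catalyst enantiomer chosen by trial, should deliver hydride to the face that gives the (S)-carbinol C7', and the Felkin–Anh preference (hydride anti to the C8 branch on C8') is expected to point the same way; the ester and the cinnamate alkene should not react at this temperature.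

Step 12
Reactants: 24 the tris-TBS ether of step 11
Product: 25 [(2S,3R,4R)-4-[(S)-hydroxy(4-hydroxy-3-methoxyphenyl)methyl]-2-(4-hydroxy-3-methoxyphenyl)oxolan-3-yl]methyl (E)-3-(4-hydroxyphenyl)prop-2-enoate (CNP0330050.2)
Conditions: Bu4NF, AcOH, THF, 0 °C
Reagents that add atoms: none
Why: Fluoride cleaves the three aryl silyl ethers, and the acetic acid buffer keeps the phenoxides protonated so that the cinnamate ester and the benzylic carbinol should survive.

**Compound list**

1 | vanillin | COc1cc(C=O)ccc1O | starting material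
2 | 4-(tert-butyldimethylsilyloxy)-3-methoxybenzaldehyde | COc1cc(C=O)ccc1O[Si](C)(C)C(C)(C)C | intermediate
3 | (E)-1-methoxy-3-(trimethylsilyloxy)buta-1,3-diene | CO/C=C/C(=C)O[Si](C)(C)C | starting material
4 | (S,E)-5-[4-(tert-butyldimethylsilyloxy)-3-methoxyphenyl]-1-methoxy-5-(trimethylsilyloxy)pent-1-en-3-one | C[Si](C)(C)O[C@H](c1ccc(O[Si](C)(C)C(C)(C)C)c(OC)c1)CC(=O)/C=C/OC | intermediate
5 | (S)-2-[4-(tert-butyldimethylsilyloxy)-3-methoxyphenyl]-2,3-dihydro-4H-pyran-4-one | O=C1C=CO[C@H](c2ccc(O[Si](C)(C)C(C)(C)C)c(OC)c2)C1 | intermediate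
6 | lithium (S)-2-[4-(tert-butyldimethylsilyloxy)-3-methoxyphenyl]-2H-pyran-4-olate | [Li]OC1=C[C@@H](c2ccc(O[Si](C)(C)C(C)(C)C)c(OC)c2)OC=C1 | intermediate
7 | lithium [(2S,3R)-2-[4-(tert-butyldimethylsilyloxy)-3-methoxyphenyl]-4-oxo-3,4-dihydro-2H-pyran-3-yl]methanolate | O=C1C=CO[C@H](c2ccc(O[Si](C)(C)C(C)(C)C)c(OC)c2)[C@H]1CO[Li] | intermediate
8 | (2S,3R)-2-[4-(tert-butyldimethylsilyloxy)-3-methoxyphenyl]-3-[(triethylsilyloxy)methyl]-2,3-dihydro-4H-pyran-4-one | O=C1C=CO[C@H](c2ccc(O[Si](C)(C)C(C)(C)C)c(OC)c2)[C@H]1CO[Si](CC)(CC)CC | intermediate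
9 | lithium (2S,3R)-2-[4-(tert-butyldimethylsilyloxy)-3-methoxyphenyl]-3-[(triethylsilyloxy)methyl]-3,6-dihydro-2H-pyran-4-olate | [Li]OC1=CCO[C@H](c2ccc(O[Si](C)(C)C(C)(C)C)c(OC)c2)[C@H]1CO[Si](CC)(CC)CC | intermediate
10 | (2S,3R,5RS)-2-[4-(tert-butyldimethylsilyloxy)-3-methoxyphenyl]-3-[(triethylsilyloxy)methyl]-5-(trifluoroacetyl)tetrahydro-4H-pyran-4-one | O=C1C(C(=O)C(F)(F)F)CO[C@H](c2ccc(O[Si](C)(C)C(C)(C)C)c(OC)c2)[C@H]1CO[Si](CC)(CC)CC | intermediate
11 | (2S,3R)-2-[4-(tert-butyldimethylsilyloxy)-3-methoxyphenyl]-5-diazo-3-[(triethylsilyloxy)methyl]tetrahydro-4H-pyran-4-one | O=C1C(=[N+]=[N-])CO[C@H](c2ccc(O[Si](C)(C)C(C)(C)C)c(OC)c2)[C@H]1CO[Si](CC)(CC)CC | intermediate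
12 | (2S,3R)-2-[4-(tert-butyldimethylsilyloxy)-3-methoxyphenyl]-5-diazo-3-(hydroxymethyl)tetrahydro-4H-pyran-4-one | O=C1C(=[N+]=[N-])CO[C@H](c2ccc(O[Si](C)(C)C(C)(C)C)c(OC)c2)[C@H]1CO | intermediate
13 | [(4R,5S)-5-[4-(tert-butyldimethylsilyloxy)-3-methoxyphenyl]-4-(hydroxymethyl)oxolan-3-ylidene]methanone (ketene) | O=C=C1CO[C@H](c2ccc(O[Si](C)(C)C(C)(C)C)c(OC)c2)[C@H]1CO | intermediate
14 | (3aR,4S,6aR)-4-[4-(tert-butyldimethylsilyloxy)-3-methoxyphenyl]tetrahydro-1H,3H-furo[3,4-c]furan-1-one (cis-fused lactone) | O=C1[C@H]2CO[C@H](c3ccc(O[Si](C)(C)C(C)(C)C)c(OC)c3)[C@H]2CO1 | intermediate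
15 | 4-bromo-2-methoxyphenol | COc1cc(Br)ccc1O | starting material
16 | (4-bromo-2-methoxyphenoxy)(tert-butyl)dimethylsilane | COc1cc(Br)ccc1O[Si](C)(C)C(C)(C)C | intermediate
17 | [4-(tert-butyldimethylsilyloxy)-3-methoxyphenyl]lithium | COc1cc([Li])ccc1O[Si](C)(C)C(C)(C)C | intermediate
18 | lithium (3aR,4S,6aR)-1,4-bis[4-(tert-butyldimethylsilyloxy)-3-methoxyphenyl]tetrahydro-1H,3H-furo[3,4-c]furan-1-olate (C1 epimers) | [Li]OC1(c2ccc(O[Si](C)(C)C(C)(C)C)c(OC)c2)[C@H]2CO[C@H](c3ccc(O[Si](C)(C)C(C)(C)C)c(OC)c3)[C@H]2CO1 | intermediate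
19 | [4-(tert-butyldimethylsilyloxy)-3-methoxyphenyl][(3R,4R,5S)-5-[4-(tert-butyldimethylsilyloxy)-3-methoxyphenyl]-4-(hydroxymethyl)oxolan-3-yl]methanone | O=C(c1ccc(O[Si](C)(C)C(C)(C)C)c(OC)c1)[C@H]1CO[C@H](c2ccc(O[Si](C)(C)C(C)(C)C)c(OC)c2)[C@H]1CO | intermediate
20 | (E)-p-coumaric acid | OC(=O)/C=C/c1ccc(O)cc1 | starting material
21 | tert-butyldimethylsilyl (E)-3-[4-(tert-butyldimethylsilyloxy)phenyl]prop-2-enoate | CC(C)(C)[Si](C)(C)OC(=O)/C=C/c1ccc(O[Si](C)(C)C(C)(C)C)cc1 | intermediate
22 | (E)-3-[4-(tert-butyldimethylsilyloxy)phenyl]prop-2-enoic acid | OC(=O)/C=C/c1ccc(O[Si](C)(C)C(C)(C)C)cc1 | intermediate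
23 | [(2S,3R,4R)-4-[4-(tert-butyldimethylsilyloxy)-3-methoxybenzoyl]-2-[4-(tert-butyldimethylsilyloxy)-3-methoxyphenyl]oxolan-3-yl]methyl (E)-3-[4-(tert-butyldimethylsilyloxy)phenyl]prop-2-enoate | O=C(c1ccc(O[Si](C)(C)C(C)(C)C)c(OC)c1)[C@H]1CO[C@H](c2ccc(O[Si](C)(C)C(C)(C)C)c(OC)c2)[C@H]1COC(=O)/C=C/c1ccc(O[Si](C)(C)C(C)(C)C)cc1 | intermediate
24 | [(2S,3R,4R)-2-[4-(tert-butyldimethylsilyloxy)-3-methoxyphenyl]-4-[(S)-[4-(tert-butyldimethylsilyloxy)-3-methoxyphenyl](hydroxy)methyl]oxolan-3-yl]methyl (E)-3-[4-(tert-butyldimethylsilyloxy)phenyl]prop-2-enoate | COc1cc([C@@H](O)[C@H]2CO[C@H](c3ccc(O[Si](C)(C)C(C)(C)C)c(OC)c3)[C@H]2COC(=O)/C=C/c2ccc(O[Si](C)(C)C(C)(C)C)cc2)ccc1O[Si](C)(C)C(C)(C)C | intermediate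
25 | [(2S,3R,4R)-4-[(S)-hydroxy(4-hydroxy-3-methoxyphenyl)methyl]-2-(4-hydroxy-3-methoxyphenyl)oxolan-3-yl]methyl (E)-3-(4-hydroxyphenyl)prop-2-enoate | COc1cc([C@@H](O)[C@H]2CO[C@H](c3ccc(O)c(OC)c3)[C@H]2COC(=O)/C=C/c2ccc(O)cc2)ccc1O | target

**Count**

Total steps: 12. Longest linear sequence: 10 steps (1, 2, 3, 4, 5, 6, 8, 10, 11, 12) from vanillin.

**Steps most likely to fail**

Step 6. What may go wrong: carbene-type side paths of the diazo ketone (1,2-hydride shift from the OCH2 group back to the enone, O–H insertion), retro-aldol loss of formaldehyde from the β-hydroxy ketone, or unproductive intermolecular ketene capture. The fallback sets out from 11 and comes back at 14; it separates ring contraction from lactone closure. Irradiation of the silyl-protected diazo ketone 11 (365 nm) in MeOH at −40 °C lets the solvent capture the ketene and should give methyl (3RS,4R,5S)-5-[4-(tert-butyldimethylsilyloxy)-3-methoxyphenyl]-4-[(triethylsilyloxy)methyl]oxolane-3-carboxylate F1 as a mixture at the ester-bearing carbon. PPTS in MeOH then removes the triethylsilyl group to give methyl (3RS,4R,5S)-5-[4-(tert-butyldimethylsilyloxy)-3-methoxyphenyl]-4-(hydroxymethyl)oxolane-3-carboxylate F2. DBU in toluene equilibrates the ester-bearing centre, and only the cis epimer can lactonise, so the material should funnel to 14.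

Step 3. What may go wrong: ring opening of the cross-conjugated lithium enolate (a 4-oxido-2H-pyran) to an acyclic dienone enolate on warming, double hydroxymethylation, or hemiformal formation with excess formaldehyde. The fallback sets out from 2 and comes back at 8; it brings C9 in with the diene instead of by enolate chemistry on the ring. Commercial (E)-4-methoxybut-3-en-2-one (CO/C=C/C(C)=O) is deprotonated with LiN(iPr)2 at −78 °C and treated with monomeric formaldehyde to give (E)-5-hydroxy-1-methoxypent-1-en-3-one F3; this acyclic enolate cannot ring-open. Me3SiOTf (2.2 equiv) and Et3N convert it into (1E,3Z)-1-methoxy-3,5-bis(trimethylsilyloxy)penta-1,3-diene F4. F4 and 2 under the conditions of step 2, followed by CF3CO2H and brief DBU equilibration of the epimerisable C3, should give (2S,3R)-2-[4-(tert-butyldimethylsilyloxy)-3-methoxyphenyl]-3-(hydroxymethyl)-2,3-dihydro-4H-pyran-4-one F5. Et3SiCl and imidazole then give 8.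

Step 10. What may go wrong: enolisation of the open-chain aryl ketone at C8' with loss of the cis relationship to C8, or sluggish acylation because the substrate rests as the hemiketal. The fallback sets out from 19 and comes back at 24; it reduces before it acylates, so the epimerisable keto ester is never formed. NaBH4 with CeCl3·7H2O in MeOH at −40 °C reduces the ketone of the open tautomer of 19 under Felkin–Anh control and should give (S)-[4-(tert-butyldimethylsilyloxy)-3-methoxyphenyl][(3R,4R,5S)-5-[4-(tert-butyldimethylsilyloxy)-3-methoxyphenyl]-4-(hydroxymethyl)oxolan-3-yl]methanol F6. Site-selective acylation of its primary hydroxyl with 22 (DCC, DMAP 0.1 equiv, CH2Cl2, −20 °C) then gives 24.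

**Further compounds**

F1 | step 6 | methyl (3RS,4R,5S)-5-[4-(tert-butyldimethylsilyloxy)-3-methoxyphenyl]-4-[(triethylsilyloxy)methyl]oxolane-3-carboxylate | COC(=O)C1CO[C@H](c2ccc(O[Si](C)(C)C(C)(C)C)c(OC)c2)[C@H]1CO[Si](CC)(CC)CC
F2 | step 6 | methyl (3RS,4R,5S)-5-[4-(tert-butyldimethylsilyloxy)-3-methoxyphenyl]-4-(hydroxymethyl)oxolane-3-carboxylate | COC(=O)C1CO[C@H](c2ccc(O[Si](C)(C)C(C)(C)C)c(OC)c2)[C@H]1CO
F3 | step 3 | (E)-5-hydroxy-1-methoxypent-1-en-3-one | CO/C=C/C(=O)CCO
F4 | step 3 | (1E,3Z)-1-methoxy-3,5-bis(trimethylsilyloxy)penta-1,3-diene | CO/C=C/C(O[Si](C)(C)C)=C/CO[Si](C)(C)C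
F5 | step 3 | (2S,3R)-2-[4-(tert-butyldimethylsilyloxy)-3-methoxyphenyl]-3-(hydroxymethyl)-2,3-dihydro-4H-pyran-4-one | O=C1C=CO[C@H](c2ccc(O[Si](C)(C)C(C)(C)C)c(OC)c2)[C@H]1CO
F6 | step 10 | (S)-[4-(tert-butyldimethylsilyloxy)-3-methoxyphenyl][(3R,4R,5S)-5-[4-(tert-butyldimethylsilyloxy)-3-methoxyphenyl]-4-(hydroxymethyl)oxolan-3-yl]methanol | COc1cc([C@@H](O)[C@H]2CO[C@H](c3ccc(O[Si](C)(C)C(C)(C)C)c(OC)c3)[C@H]2CO)ccc1O[Si](C)(C)C(C)(C)C
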